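**Assumptions:** The target has no stereocentres (it is achiral), so no stereocontrol is needed. (2‑Methoxy‑3‑methylphenyl)methanol is taken as a catalogue compound. The route is a design from known reaction classes and has not been run.

## Retrosynthetic overview
1. Target ⇐ phenolic MOM ether of the target (last step is deprotection) ⇐ the keto alcohol by O‑acetylation.
2. Diaryl ketone C–C bond ⇐ ortho‑lithiated benzyl alkoxide (ring B, lithiated between OMOM and CH2OLi) + 2,6‑dimethoxybenzoyl chloride (ring A).
3. Ring B ⇐ (2‑methoxy‑3‑methylphenyl)methanol by sterically controlled C–H borylation/oxidation at C5, then phenol‑selective MOM protection.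
4. No rings are formed: both benzene rings are purchased and the only skeletal bond made is aryl–C(=O).

## Route

**Step 1**
Reactants: 1, (2‑methoxy‑3‑methylphenyl)methanol
Product: 2, 3‑(hydroxymethyl)‑4‑methoxy‑5‑methylphenol
Conditions: HBpin (1.1 equiv, caps OH as OBpin); [Ir(OMe)(cod)]2 (1.5 mol %), dtbpy (3 mol %), B2pin2, THF, 80 °C; then aq NaOH/H2O2, 0 °C; Na2S2O3 work‑up
Reagents that add atoms: hydrogen peroxide, OO (supplies the phenolic O). Bis(pinacolato)diboron, CC1(C)OB(OC1(C)C)B1OC(C)(C)C(C)(C)O1, installs a transient Bpin that is not retained.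
Why: Ir‑catalysed C–H borylation is sterically controlled, and C5 is the only ring C–H without an ortho substituent in this 1,2,3‑trisubstituted arene; one‑pot oxidation of the aryl‑Bpin gives the phenol and the O–Bpin hydrolyses on work‑up.

**Step 2**
Reactants: 2, 3‑(hydroxymethyl)‑4‑methoxy‑5‑methylphenol
Product: 3, [2‑methoxy‑3‑methyl‑5‑(methoxymethoxy)phenyl]methanol
Conditions: NaH (1.0 equiv), THF/DMF, 0 °C; then MOMCl (1.05 equiv), 0 °C → rt
Reagents that add atoms: chloromethyl methyl ether (MOMCl), COCCl
Why: One equivalent of base deprotonates only the phenol (pKa about 10 versus about 15 for the benzylic alcohol), so Williamson‑type O‑alkylation gives the aryl MOM ether selectively.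

**Step 3**
Reactants: 3, [2‑methoxy‑3‑methyl‑5‑(methoxymethoxy)phenyl]methanol; 4, 2,6‑dimethoxybenzoyl chloride
Product: 5, (2,6‑dimethoxyphenyl)[2‑(hydroxymethyl)‑3‑methoxy‑4‑methyl‑6‑(methoxymethoxy)phenyl]methanone (in equilibrium with its cyclic hemiketal)
Conditions: n‑BuLi (2.2 equiv), TMEDA, Et2O, 0 °C → rt, 2 h; then 4 (1.0 equiv), THF, −78 → 0 °C; aq NH4Cl
Reagents that add atoms: compound 4, COc1cccc(OC)c1C(Cl)=O (delivers the 2,6‑dimethoxybenzoyl group)
Why: Directed ortho‑metalation occurs at the carbon flanked by the two cooperating directors (OMOM and CH2OLi). C‑acylation, or O‑acylation followed by anionic homo‑Fries transfer, converges on the same lithium lactolate, which masks the ketone against over‑addition.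

**Step 4**
Reactants: 5, the keto alcohol from step 3
Product: 6, [2‑(2,6‑dimethoxybenzoyl)‑6‑methoxy‑5‑methyl‑3‑(methoxymethoxy)phenyl]methyl acetate
Conditions: Ac2O (1.5 equiv), pyridine, DMAP (cat.), CH2Cl2, 0 °C → rt
Reagents that add atoms: acetic anhydride, CC(=O)OC(C)=O
Why: DMAP‑catalysed acylation of the primary alcohol of the open‑chain tautomer is far faster than acylation of the hindered tertiary hemiketal OH, and base‑mediated ring–chain equilibration funnels all material to the primary acetate.

**Step 5**
Reactants: 6, the MOM‑protected acetate from step 4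
Product: 7, Preacredinone A, [2‑(2,6‑dimethoxybenzoyl)‑3‑hydroxy‑6‑methoxy‑5‑methylphenyl]methyl acetate
Conditions: TFA/CH2Cl2 (1:10, anhydrous), 0 °C → rt; NaHCO3 work‑up
Reagents that add atoms: none
Why: Acid‑mediated acetal cleavage of the aryl MOM ether is fast because it releases a ketone‑chelated phenol. Anhydrous conditions avoid ester hydrolysis, and the benzylic acetate is poorly ionisable because its ortho‑OMe is twisted out of conjugation and an acyl group sits ortho; the three methyl ethers are inert.

## Compound list
1 | (2‑methoxy‑3‑methylphenyl)methanol | COc1c(C)cccc1CO | starting material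
2 | 3‑(hydroxymethyl)‑4‑methoxy‑5‑methylphenol | COc1c(C)cc(O)cc1CO | intermediate
3 | [2‑methoxy‑3‑methyl‑5‑(methoxymethoxy)phenyl]methanol | COCOc1cc(C)c(OC)c(CO)c1 | intermediate
4 | 2,6‑dimethoxybenzoyl chloride | COc1cccc(OC)c1C(Cl)=O | starting material
5 | (2,6‑dimethoxyphenyl)[2‑(hydroxymethyl)‑3‑methoxy‑4‑methyl‑6‑(methoxymethoxy)phenyl]methanone | COCOc1cc(C)c(OC)c(CO)c1C(=O)c1c(OC)cccc1OC | intermediate
6 | [2‑(2,6‑dimethoxybenzoyl)‑6‑methoxy‑5‑methyl‑3‑(methoxymethoxy)phenyl]methyl acetate | COCOc1cc(C)c(OC)c(COC(C)=O)c1C(=O)c1c(OC)cccc1OC | intermediate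
7 | Preacredinone A, [2‑(2,6‑dimethoxybenzoyl)‑3‑hydroxy‑6‑methoxy‑5‑methylphenyl]methyl acetate | COc1cccc(OC)c1C(=O)c1c(O)cc(C)c(OC)c1COC(C)=O | target

## Summary
Total steps: 5. Longest linear sequence: 5 (compound 4 is purchased).

Steps most likely to fail, each with a fallback that changes the approach:
1. **Step 3 (dilithiation/acylation with a hindered acid chloride).** Fallback: reverse the polarity. Quench the dianion of 3 with CO2 to give 4‑methoxy‑7‑(methoxymethoxy)‑5‑methylphthalide, then open the lactone with 2,6‑dimethoxyphenyllithium (1,3‑dimethoxybenzene, n‑BuLi) to reach 5.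
2. **Step 1 (C–H borylation with a free alcohol; possible over‑oxidation of the electron‑rich phenol).** Fallback: replace C–H activation with electrophilic substitution and cross‑coupling. Brominate methyl 2‑methoxy‑3‑methylbenzoate (para to OMe and meta to the ester, giving the 5‑bromide), carry out Pd‑catalysed hydroxylation (Pd2dba3/tBuXPhos, KOH), then MOM protection and LiAlH4 reduction to 3.
3. **Step 5 (MOM removal in the presence of the benzylic acetate).** Fallback: change the order of events. Remove the MOM group from 5 before any ester is present, peracetylate, then selectively cleave the more labile phenolic acetate (NH4OAc, aq MeOH); alternatively acetylate only the primary alcohol with lipase/vinyl acetate.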